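Readings and results were generated by integration from invented constants; scatter was added.

Target is the peak I follow in a closed, isothermal flask where substrate meets reagent over free catalyst, and I want to know how much isomer of the product A stands against it.

- red: substrate 1.9 M; reagent 2.7 M; free catalyst 3.8 mM; run made earlier
- flask: substrate 1.9 M; reagent 1.90 M; free catalyst 3.8 mM; time 5.0 min

red run (percent of the substrate charged)

| time / min | isomer of the product A / % | target / % |
|---|---|---|
| 0.417 | 34.4 | 33.8 |
| 0.833 | 50.7 | 26.1 |
| 1.33 | 62.4 | 17.4 |
| 2.50 | 81.5 | 9.8 |
| 5.00 | 92.6 | 3.7 |

(standard deviation of a reading: 1 percentage point)

- the earlier runs were read with a standard deviation of 1 percentage point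

* ratio of isomer of the product A to target at 0.60 s
* ratio of isomer of the product A to target at 12 s
* ratio of isomer of the product A to target at 5.0 min
* which of isomer of the product A and target there is more of at 5.0 min

With the main step alone, substrate + reagent giving target and isomer in a fixed split, the ratio of isomer to target stays put. But in the red run it climbs from 1.02 to 25.0, so I add a second step, target passing into the isomer over free catalyst, pseudo-first-order at a given catalyst charge. The fraction of target left between the first and third red readings gives a half-life of 0.953 min, a reading with the feed still inside it. That is short against 5.0 min, but plain decay at this half-life from the first red reading leaves 1.21% at 5.00 min, and the red reading there is higher, at 3.7%.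

The third addition is the substrate and reagent still present, and as a working assumption I take late target to follow F, the product of their concentrations left. At 2.50 min the red balance leaves 8.70% of the substrate, so F is 0.160 M^2 and target over F is 0.614 M⁻²: this is the tail coefficient g, late target as a fraction of substrate charged per unit of F at one catalyst charge. The red reading at 5.00 min gives 0.605 M⁻², though both carry the scatter of the balance.

The fractions left at 2.50 min also give a second-order constant of 0.707 M⁻¹ min⁻¹. With its equal charges, I reckon that the flask keeps 13.0% of each at 5.0 min. Its catalyst charge matches the red run's, so g carries over and I reckon target at 3.73% and a ratio of 22.4.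

The forecast gives 0.6, 0.75 and 26 with isomer of the product A ahead, starting from "Target falls while the isomer keeps rising", and its late ratio stands above mine.

The flask gives 0.338, 0.619 and 18.7, with isomer of the product A ahead at 81.4% against 4.34% of target.

    substrate + reagent ⇌ target (K = 1.30 M⁻¹, k = 0.0460 M⁻¹ s⁻¹)
    substrate + reagent ⇌ isomer of the product A (K = 44.0 M⁻¹, k = 0.0150 M⁻¹ s⁻¹)
    target + free catalyst ⇌ isomer of the product A + free catalyst, rate k3*[free catalyst]*[target] forward; the back reaction follows from the equilibrium constant (k = 3.20 M⁻¹ s⁻¹)
    substrate + free catalyst → spent catalyst (k = 0.00270 M⁻¹ s⁻¹)
    target ⇌ isomer of the product B (K = 0.240, k = 0.0360 s⁻¹)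

At 5.0 min the flask makes target at 0.204 of the rate at which it uses it up, each step taken net, and g times the simulated substrate and reagent gives 3.87% against the 4.34% of target standing there. In the neighbour flask with 0.76 M of reagent, at the same catalyst charge, 61.1% of substrate and 3.02% of reagent left give 1.64% by g, against a simulated target of 1.96%.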